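**Retrosynthetic overview**

1. The target is the bis(2‑trimethylsilylethyl) ester of itself after fluoride cleavage; that ester is made by forming C9–C10 last, in an Ir‑photoredox decarboxylative conjugate addition of an A‑ring tertiary acid to a bicyclo[3.2.1]octenone aldehyde (sets C9 and quaternary C10).
2. The A‑ring acid comes from a catalytic desymmetrising alcoholysis of a meso bridged anhydride (one enantiotopic carboxyl becomes C19, the other is later lost as CO2). The anhydride comes from a Diels–Alder reaction of benzyl pentadienoate with citraconic anhydride, C‑methylation and hydrogenation.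
3. The C/D enone comes from a Pd‑catalysed intramolecular α′‑alkenylation (C13–C16, closes ring D) of a 4,4‑disubstituted cyclohexenone, made by Stork–Danheiser transposition after a Pd‑catalysed decarboxylative asymmetric allylation (sets C8) of a cyclohexane‑1,3‑dione vinylogous ester.
4. Ring order: ring A (Diels–Alder) and ring C (from the dione) are made separately, ring D is closed on the C‑ring fragment, and the two halves are joined last.

Atom labels C1–C20 follow ent‑kaurane numbering of the target (C6 = carboxyl on C5, C7 = formyl carbon, C19 = carboxyl on C4, C20 = methyl on C10).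

The sense of induction of the bis‑cinchona catalyst on the new meso substrate 8 is not known; the pseudo‑enantiomer used is the one that esterifies the carbonyl shown.

**Route**

Step 1
Reactants: 1 (2E)-penta-2,4-dienoic acid
Product: 2 benzyl (2E)-penta-2,4-dienoate
Conditions: BnBr, K2CO3, DMF, 23 °C
Reagents that add atoms: benzyl bromide BrCc1ccccc1
Why: Carboxylate O‑alkylation (SN2) installs an ester that activates C10–H for the later enolate methylation and is removed by hydrogenolysis in step 5.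

Step 2
Reactants: 2 benzyl (2E)-penta-2,4-dienoate; 3 citraconic anhydride
Product: 4 benzyl rac-(3aS,4S,7aR)-7a-methyl-1,3-dioxo-1,3,3a,4,7,7a-hexahydro-2-benzofuran-4-carboxylate
Conditions: toluene, BHT (cat.), 130 °C, sealed tube
Reagents that add atoms: none
Why: Diels–Alder cycloaddition in which the CH2 terminus of the diene bonds to the methyl‑bearing carbon of the anhydride (steric and frontier‑orbital preferences agree) and the endo transition state puts the benzyl ester cis to the cis‑fused anhydride, so the cis relation of the C4 and C5 carboxyls is set here.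

Step 3
Reactants: 4 benzyl rac-(3aS,4S,7aR)-7a-methyl-1,3-dioxo-1,3,3a,4,7,7a-hexahydro-2-benzofuran-4-carboxylate
Product: 5 rac-(1R,5S,6S)-5-[(benzyloxy)carbonyl]-1-methyl-6-{[2-(trimethylsilyl)ethoxy]carbonyl}cyclohex-3-ene-1-carboxylic acid
Conditions: Me3SiCH2CH2OH, DMAP (cat.), Et3N, CH2Cl2, 0 → 23 °C
Reagents that add atoms: 2-(trimethylsilyl)ethanol C[Si](C)(C)CCO
Why: DMAP‑catalysed alcoholysis of the unsymmetrical anhydride takes place at the carbonyl on the tertiary carbon (C6) rather than the one on the quaternary carbon, leaving the C19 acid free without touching a stereocentre.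

Step 4
Reactants: 5 rac-(1R,5S,6S)-5-[(benzyloxy)carbonyl]-1-methyl-6-{[2-(trimethylsilyl)ethoxy]carbonyl}cyclohex-3-ene-1-carboxylic acid
Product: 6 rac-(1R,5S,6R)-5-[(benzyloxy)carbonyl]-1,5-dimethyl-6-{[2-(trimethylsilyl)ethoxy]carbonyl}cyclohex-3-ene-1-carboxylic acid
Conditions: LDA (2.3 equiv), THF, −78 °C; MeI, −78 → −20 °C; aq. HCl work‑up
Reagents that add atoms: iodomethane CI
Why: Ester dienolate α‑alkylation: after the acid is deprotonated, LDA removes the allylic α‑H of the benzyl ester and MeI is expected to enter anti to the adjacent pseudo‑axial C5 ester (A1,3‑strain‑controlled conformation), giving the isomer with all three carboxyl carbons cis.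

Step 5
Reactants: 6 rac-(1R,5S,6R)-5-[(benzyloxy)carbonyl]-1,5-dimethyl-6-{[2-(trimethylsilyl)ethoxy]carbonyl}cyclohex-3-ene-1-carboxylic acid
Product: 7 (1R,2s,3S)-1,3-dimethyl-2-{[2-(trimethylsilyl)ethoxy]carbonyl}cyclohexane-1,3-dicarboxylic acid (meso)
Conditions: H2 (3 atm), 10% Pd/C, EtOAc, 23 °C
Reagents that add atoms: none
Why: Heterogeneous hydrogenation saturates the ring alkene and hydrogenolyses the benzyl ester in one operation, which makes the two flanking carboxyls equivalent and the molecule meso.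

Step 6
Reactants: 7 (1R,2s,3S)-1,3-dimethyl-2-{[2-(trimethylsilyl)ethoxy]carbonyl}cyclohexane-1,3-dicarboxylic acid
Product: 8 2-(trimethylsilyl)ethyl (1R,5S,9s)-1,5-dimethyl-2,4-dioxo-3-oxabicyclo[3.3.1]nonane-9-carboxylate (meso)
Conditions: Ac2O, 80 °C
Reagents that add atoms: none
Why: Dehydrative cyclisation of a cis‑1,3‑diacid to a bridged glutaric anhydride (as with Kemp's triacid), possible only for the all‑cis isomer, gives a meso anhydride whose two carbonyls are enantiotopic.

Step 7
Reactants: 8 2-(trimethylsilyl)ethyl (1R,5S,9s)-1,5-dimethyl-2,4-dioxo-3-oxabicyclo[3.3.1]nonane-9-carboxylate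
Product: 9 (1S,2S,3R)-1,3-dimethyl-2,3-bis{[2-(trimethylsilyl)ethoxy]carbonyl}cyclohexane-1-carboxylic acid
Conditions: (DHQD)2AQN or (DHQ)2AQN (20 mol %; whichever leads to 9), Me3SiCH2CH2OH (5 equiv), Et2O, −20 °C
Reagents that add atoms: 2-(trimethylsilyl)ethanol C[Si](C)(C)CCO
Why: Proposed new method: catalytic enantioselective desymmetrising alcoholysis of a bridged, α,α′‑diquaternary (Kemp‑type) glutaric anhydride with 2‑(trimethylsilyl)ethanol, in which the quinuclidine nitrogen of the bis‑cinchona catalyst acts as a chiral general base that delivers the alcohol to one of the two enantiotopic carbonyls, fixing the absolute configuration of C4 and C5 and deciding that the C4 carboxyl becomes C19 while the other stays free for decarboxylation; the closest known reaction is the Deng/Bolm cinchona‑alkaloid‑catalysed alcoholysis of meso succinic and 3‑substituted glutaric anhydrides with methanol or benzyl alcohol, not yet shown for fully α‑substituted bridged anhydrides or this alcohol.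

Step 8
Reactants: 10 cyclohexane-1,3-dione
Product: 11 3-(2-methylpropoxy)cyclohex-2-en-1-one
Conditions: i-BuOH, TsOH·H2O (cat.), toluene, reflux, Dean–Stark
Reagents that add atoms: 2-methylpropan-1-ol CC(C)CO
Why: Acid‑catalysed condensation of the 1,3‑dione with the alcohol gives the vinylogous ester needed for Stork–Danheiser chemistry.

Step 9
Reactants: 12 2-chloroprop-2-en-1-ol
Product: 13 2-chloroprop-2-en-1-yl 1H-imidazole-1-carboxylate
Conditions: CDI, THF, 0 → 23 °C
Reagents that add atoms: 1,1'-carbonyldiimidazole O=C(n1ccnc1)n1ccnc1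
Why: Acyl transfer from CDI to the alcohol gives a stable alkoxycarbonylating agent.

Step 10
Reactants: 11 3-(2-methylpropoxy)cyclohex-2-en-1-one; 13 2-chloroprop-2-en-1-yl 1H-imidazole-1-carboxylate
Product: 14 2-chloroprop-2-en-1-yl rac-4-(2-methylpropoxy)-2-oxocyclohex-3-ene-1-carboxylate
Conditions: LDA (2.1 equiv), THF, −78 °C; then 13, −78 → −20 °C; NH4Cl
Reagents that add atoms: none
Why: Kinetic α′‑deprotonation of the vinylogous ester and Claisen‑type C‑acylation with the acyl imidazole give the β‑keto ester.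

Step 11
Reactants: 14 2-chloroprop-2-en-1-yl rac-4-(2-methylpropoxy)-2-oxocyclohex-3-ene-1-carboxylate
Product: 15 2-chloroprop-2-en-1-yl rac-1-(hydroxymethyl)-4-(2-methylpropoxy)-2-oxocyclohex-3-ene-1-carboxylate
Conditions: aq. CH2O (37%), KHCO3 (cat.), THF, 23 °C
Reagents that add atoms: formaldehyde C=O
Why: Base‑catalysed aldol (hydroxymethylation) of the β‑keto ester with formaldehyde introduces C7 and creates the quaternary carbon as a racemate.

Step 12
Reactants: 15 2-chloroprop-2-en-1-yl rac-1-(hydroxymethyl)-4-(2-methylpropoxy)-2-oxocyclohex-3-ene-1-carboxylate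
Product: 16 2-chloroprop-2-en-1-yl rac-1-{[(tert-butyldiphenylsilyl)oxy]methyl}-4-(2-methylpropoxy)-2-oxocyclohex-3-ene-1-carboxylate
Conditions: TBDPSCl, imidazole, DMF, 23 °C
Reagents that add atoms: tert-butyl(chloro)diphenylsilane CC(C)(C)[Si](Cl)(c1ccccc1)c1ccccc1
Why: Silylation of the primary alcohol blocks retro‑aldol loss of formaldehyde and keeps the oxygen inert through the palladium steps.

Step 13
Reactants: 16 2-chloroprop-2-en-1-yl rac-1-{[(tert-butyldiphenylsilyl)oxy]methyl}-4-(2-methylpropoxy)-2-oxocyclohex-3-ene-1-carboxylate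
Product: 17 (6S)-6-{[(tert-butyldiphenylsilyl)oxy]methyl}-6-(2-chloroprop-2-en-1-yl)-3-(2-methylpropoxy)cyclohex-2-en-1-one
Conditions: Pd2(dba)3 (2.5 mol %), (S)-t-BuPHOX (6.25 mol %), toluene, 30 °C
Reagents that add atoms: none
Why: Pd‑catalysed decarboxylative asymmetric allylic alkylation (Tsuji–Trost type, Stoltz): loss of CO2 gives a prochiral enolate/π‑allyl pair that recombines under control of the (S)‑PHOX ligand, setting the C8 quaternary stereocentre with the same facial sense as in (S)‑2‑allyl‑2‑methylcyclohexanone.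

Step 14
Reactants: 17 (6S)-6-{[(tert-butyldiphenylsilyl)oxy]methyl}-6-(2-chloroprop-2-en-1-yl)-3-(2-methylpropoxy)cyclohex-2-en-1-one
Product: 19 (4R)-4-{[(tert-butyldiphenylsilyl)oxy]methyl}-4-(2-chloroprop-2-en-1-yl)cyclohex-2-en-1-one, via allylic alcohol 18 (not isolated)
Conditions: DIBAL-H, toluene, −78 °C; then 1 M aq. HCl, THF, 23 °C
Reagents that add atoms: water O
Why: Stork–Danheiser transposition (1,2‑reduction of the vinylogous ester carbonyl, then acid hydrolysis and elimination) gives the 4,4‑disubstituted enone with C8 untouched (the descriptor changes from S to R only through CIP priorities).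

Step 15
Reactants: 19 (4R)-4-{[(tert-butyldiphenylsilyl)oxy]methyl}-4-(2-chloroprop-2-en-1-yl)cyclohex-2-en-1-one
Product: 20 (1R,5R)-5-{[(tert-butyldiphenylsilyl)oxy]methyl}-7-methylidenebicyclo[3.2.1]oct-3-en-2-one
Conditions: Pd2(dba)3 (5 mol %), P(t-Bu)3·HBF4 (12 mol %), K3PO4 (3 equiv), toluene, 100 °C
Reagents that add atoms: none
Why: Pd‑catalysed intramolecular α′‑alkenylation of the ketone enolate (Buchwald–Hartwig‑type enolate coupling): oxidative addition into the vinyl chloride, attack by the only enolisable position (C13), and the tether from C8 forces the cis 1,3‑bridge, which fixes C13 and closes ring D with its exocyclic methylene.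

Step 16
Reactants: 20 (1R,5R)-5-{[(tert-butyldiphenylsilyl)oxy]methyl}-7-methylidenebicyclo[3.2.1]oct-3-en-2-one
Product: 21 (1R,5R)-5-(hydroxymethyl)-7-methylidenebicyclo[3.2.1]oct-3-en-2-one
Conditions: TBAF, AcOH (1:1), THF, 23 °C
Reagents that add atoms: none
Why: Fluoride desilylation, buffered with acetic acid so that the free alkoxide cannot undergo vinylogous retro‑aldol loss of formaldehyde.

Step 17
Reactants: 21 (1R,5R)-5-(hydroxymethyl)-7-methylidenebicyclo[3.2.1]oct-3-en-2-one
Product: 22 (1R,5R)-6-methylidene-4-oxobicyclo[3.2.1]oct-2-ene-1-carbaldehyde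
Conditions: Dess–Martin periodinane, CH2Cl2, 0 → 23 °C
Reagents that add atoms: none
Why: Dess–Martin oxidation converts the neopentyl primary alcohol into the non‑enolisable aldehyde under neutral conditions, which also makes the group next to C9 as small as possible for the coupling.

Step 18
Reactants: 9 (1S,2S,3R)-1,3-dimethyl-2,3-bis{[2-(trimethylsilyl)ethoxy]carbonyl}cyclohexane-1-carboxylic acid; 22 (1R,5R)-6-methylidene-4-oxobicyclo[3.2.1]oct-2-ene-1-carbaldehyde
Product: 23 bis[2-(trimethylsilyl)ethyl] (1R,2S,3S)-3-[(1R,2S,5R)-1-formyl-6-methylidene-4-oxobicyclo[3.2.1]octan-2-yl]-1,3-dimethylcyclohexane-1,2-dicarboxylate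
Conditions: Ir[dF(CF3)ppy]2(dtbbpy)PF6 (2 mol %), K2HPO4 (1.2 equiv), DMF, blue LEDs, 23 °C
Reagents that add atoms: none
Why: Iridium‑photoredox decarboxylative Giese (radical conjugate) addition: Ir(III)* oxidises the tertiary carboxylate, loss of CO2 gives the planar C10 radical, which adds to C9 of the enone from the exo face (anti to the two‑carbon C15–C16 bridge, setting C9) and is itself attacked on the face anti to the two cis ester groups (setting quaternary C10), after which Ir(II) reduces the α‑keto radical and the enolate is protonated.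

Step 19
Reactants: 23 bis[2-(trimethylsilyl)ethyl] (1R,2S,3S)-3-[(1R,2S,5R)-1-formyl-6-methylidene-4-oxobicyclo[3.2.1]octan-2-yl]-1,3-dimethylcyclohexane-1,2-dicarboxylate
Product: 24 (1R,2S,3S)-3-[(1R,2S,5R)-1-formyl-6-methylidene-4-oxobicyclo[3.2.1]octan-2-yl]-1,3-dimethylcyclohexane-1,2-dicarboxylic acid (target, CNP0320711.1)
Conditions: TBAF (4 equiv), THF, 0 → 23 °C; then cold 0.5 M HCl to pH 3
Reagents that add atoms: none
Why: Fluoride‑induced β‑elimination of the two 2‑(trimethylsilyl)ethyl esters (attack at silicon, so the steric shielding of both carboxyls does not matter) frees the diacid without acid or hydrogenation, leaving the aldehyde, ketone, exocyclic alkene and all stereocentres untouched.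

**Compound list**

1 | (2E)-penta-2,4-dienoic acid | C=C/C=C/C(=O)O | starting material
2 | benzyl (2E)-penta-2,4-dienoate | C=C/C=C/C(=O)OCc1ccccc1 | intermediate
3 | citraconic anhydride (3-methylfuran-2,5-dione) | CC1=CC(=O)OC1=O | starting material
4 | benzyl rac-(3aS,4S,7aR)-7a-methyl-1,3-dioxo-1,3,3a,4,7,7a-hexahydro-2-benzofuran-4-carboxylate (endo adduct, three carbonyl carbons cis; racemic, one enantiomer drawn) | O=C(OCc1ccccc1)[C@H]1C=CC[C@@]2(C)C(=O)OC(=O)[C@@H]12 | intermediate
5 | rac-(1R,5S,6S)-5-[(benzyloxy)carbonyl]-1-methyl-6-{[2-(trimethylsilyl)ethoxy]carbonyl}cyclohex-3-ene-1-carboxylic acid (all-cis; racemic) | O=C(OCc1ccccc1)[C@H]1C=CC[C@@](C)(C(=O)O)[C@H]1C(=O)OCC[Si](C)(C)C | intermediate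
6 | rac-(1R,5S,6R)-5-[(benzyloxy)carbonyl]-1,5-dimethyl-6-{[2-(trimethylsilyl)ethoxy]carbonyl}cyclohex-3-ene-1-carboxylic acid (three carboxyl carbons cis, both methyls on the other face; racemic) | O=C(OCc1ccccc1)[C@@]1(C)C=CC[C@@](C)(C(=O)O)[C@H]1C(=O)OCC[Si](C)(C)C | intermediate
7 | (1R,2s,3S)-1,3-dimethyl-2-{[2-(trimethylsilyl)ethoxy]carbonyl}cyclohexane-1,3-dicarboxylic acid (meso, all three carboxyl carbons cis) | O=C(O)[C@@]1(C)CCC[C@@](C)(C(=O)O)[C@H]1C(=O)OCC[Si](C)(C)C | intermediate
8 | 2-(trimethylsilyl)ethyl (1R,5S,9s)-1,5-dimethyl-2,4-dioxo-3-oxabicyclo[3.3.1]nonane-9-carboxylate (meso; ester on the side of the anhydride bridge) | C[C@@]1(CCC[C@]2(C)[C@H]1C(=O)OCC[Si](C)(C)C)C(=O)OC2=O | intermediate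
9 | (1S,2S,3R)-1,3-dimethyl-2,3-bis{[2-(trimethylsilyl)ethoxy]carbonyl}cyclohexane-1-carboxylic acid | O=C(O)[C@@]1(C)CCC[C@@](C)(C(=O)OCC[Si](C)(C)C)[C@H]1C(=O)OCC[Si](C)(C)C | intermediate
10 | cyclohexane-1,3-dione | O=C1CCCC(=O)C1 | starting material
11 | 3-(2-methylpropoxy)cyclohex-2-en-1-one | O=C1C=C(OCC(C)C)CCC1 | intermediate
12 | 2-chloroprop-2-en-1-ol | C=C(Cl)CO | starting material
13 | 2-chloroprop-2-en-1-yl 1H-imidazole-1-carboxylate | C=C(Cl)COC(=O)n1ccnc1 | intermediate
14 | 2-chloroprop-2-en-1-yl rac-4-(2-methylpropoxy)-2-oxocyclohex-3-ene-1-carboxylate | C=C(Cl)COC(=O)C1CCC(OCC(C)C)=CC1=O | intermediate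
15 | 2-chloroprop-2-en-1-yl rac-1-(hydroxymethyl)-4-(2-methylpropoxy)-2-oxocyclohex-3-ene-1-carboxylate | C=C(Cl)COC(=O)C1(CO)CCC(OCC(C)C)=CC1=O | intermediate
16 | 2-chloroprop-2-en-1-yl rac-1-{[(tert-butyldiphenylsilyl)oxy]methyl}-4-(2-methylpropoxy)-2-oxocyclohex-3-ene-1-carboxylate | C=C(Cl)COC(=O)C1(CO[Si](c2ccccc2)(c2ccccc2)C(C)(C)C)CCC(OCC(C)C)=CC1=O | intermediate
17 | (6S)-6-{[(tert-butyldiphenylsilyl)oxy]methyl}-6-(2-chloroprop-2-en-1-yl)-3-(2-methylpropoxy)cyclohex-2-en-1-one | C=C(Cl)C[C@]1(CO[Si](c2ccccc2)(c2ccccc2)C(C)(C)C)CCC(OCC(C)C)=CC1=O | intermediate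
18 | (6S)-6-{[(tert-butyldiphenylsilyl)oxy]methyl}-6-(2-chloroprop-2-en-1-yl)-3-(2-methylpropoxy)cyclohex-2-en-1-ol (carbinol configuration not defined; erased in the same step) | C=C(Cl)C[C@]1(CO[Si](c2ccccc2)(c2ccccc2)C(C)(C)C)CCC(OCC(C)C)=CC1O | intermediate
19 | (4R)-4-{[(tert-butyldiphenylsilyl)oxy]methyl}-4-(2-chloroprop-2-en-1-yl)cyclohex-2-en-1-one | C=C(Cl)C[C@]1(CO[Si](c2ccccc2)(c2ccccc2)C(C)(C)C)CCC(=O)C=C1 | intermediate
20 | (1R,5R)-5-{[(tert-butyldiphenylsilyl)oxy]methyl}-7-methylidenebicyclo[3.2.1]oct-3-en-2-one | C=C1C[C@]2(CO[Si](c3ccccc3)(c3ccccc3)C(C)(C)C)C[C@H]1C(=O)C=C2 | intermediate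
21 | (1R,5R)-5-(hydroxymethyl)-7-methylidenebicyclo[3.2.1]oct-3-en-2-one | C=C1C[C@]2(CO)C[C@H]1C(=O)C=C2 | intermediate
22 | (1R,5R)-6-methylidene-4-oxobicyclo[3.2.1]oct-2-ene-1-carbaldehyde | C=C1C[C@]2(C=O)C[C@H]1C(=O)C=C2 | intermediate
23 | bis[2-(trimethylsilyl)ethyl] (1R,2S,3S)-3-[(1R,2S,5R)-1-formyl-6-methylidene-4-oxobicyclo[3.2.1]octan-2-yl]-1,3-dimethylcyclohexane-1,2-dicarboxylate | C=C1C[C@]2(C=O)C[C@H]1C(=O)C[C@H]2[C@]1(C)CCC[C@@](C)(C(=O)OCC[Si](C)(C)C)[C@H]1C(=O)OCC[Si](C)(C)C | intermediate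
24 | (1R,2S,3S)-3-[(1R,2S,5R)-1-formyl-6-methylidene-4-oxobicyclo[3.2.1]octan-2-yl]-1,3-dimethylcyclohexane-1,2-dicarboxylic acid | C=C1C[C@]2(C=O)C[C@H]1C(=O)C[C@H]2[C@]1(C)CCC[C@@](C)(C(=O)O)[C@H]1C(=O)O | target

**Step count**

Total: 19 steps. Longest linear sequence: 11 steps (steps 8, 10–17 from cyclohexane‑1,3‑dione, then 18 and 19); the A‑ring branch is 7 steps before the union.

**Three steps most likely to fail**

Step 7 (the proposed new desymmetrisation). The two carbonyls of 8 sit on quaternary carbons, so the catalysed alcoholysis may be slow or poorly selective. Fallback with known chemistry, starting from 8: open the anhydride without a chiral catalyst (Me3SiCH2CH2OH, DMAP, Et3N, CH2Cl2), which gives 9 as a racemate with its enantiomer, the ent‑hemiester F1. Resolve classically by fractional crystallisation of the 1‑phenylethylammonium salt of 9 F2 (amine enantiomer chosen to crystallise with 9) and acidify; this returns to the route at 9.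

Step 18 (fragment union). A tertiary radical must add to an enone carbon next to a quaternary bridgehead, and direct oxidation of the hindered carboxylate may be inefficient. Fallback, starting from 9: make the N‑hydroxyphthalimide ester F3 (N‑hydroxyphthalimide, DIC, DMAP, CH2Cl2), then generate the same C10 radical reductively and couple it with 22 under Okada/Overman conditions (Ru(bpy)3(PF6)2, Hantzsch ester, i‑Pr2NEt·HBF4, CH2Cl2, blue LEDs), which are established for tertiary‑radical fragment couplings; this returns to the route at 23.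

Step 15 (ring D closure). Oxidative addition into the vinyl chloride and coupling at the enolate may be sluggish. Fallback, starting from 19: excess LDA (THF, −78 → 0 °C) dehydrochlorinates the 2‑chloroallyl group to give the propargyl enone F4; TBSOTf/Et3N then gives the cross‑conjugated silyl dienol ether F5; a cationic gold(I) catalyst ([JohnPhosAu(MeCN)]SbF6, CH2Cl2/MeOH) closes the ring by 5‑exo‑dig Conia‑ene‑type carbocyclisation onto the alkyne (Toste), returning to the route at 20.

**Further compounds**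

F1 | step 7 | (1R,2R,3S)-1,3-dimethyl-2,3-bis{[2-(trimethylsilyl)ethoxy]carbonyl}cyclohexane-1-carboxylic acid (enantiomer of 9) | O=C(O)[C@]1(C)CCC[C@](C)(C(=O)OCC[Si](C)(C)C)[C@@H]1C(=O)OCC[Si](C)(C)C
F2 | step 7 | 1-phenylethylammonium salt of 9 (one enantiomer of the amine, its configuration not encoded in the SMILES) | CC([NH3+])c1ccccc1.[O-]C(=O)[C@@]1(C)CCC[C@@](C)(C(=O)OCC[Si](C)(C)C)[C@H]1C(=O)OCC[Si](C)(C)C
F3 | step 18 | 1,3-dioxoisoindolin-2-yl ester (N-hydroxyphthalimide ester) of 9 | O=C(ON1C(=O)c2ccccc2C1=O)[C@@]1(C)CCC[C@@](C)(C(=O)OCC[Si](C)(C)C)[C@H]1C(=O)OCC[Si](C)(C)C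
F4 | step 15 | (4R)-4-{[(tert-butyldiphenylsilyl)oxy]methyl}-4-(prop-2-yn-1-yl)cyclohex-2-en-1-one | C#CC[C@]1(CO[Si](c2ccccc2)(c2ccccc2)C(C)(C)C)CCC(=O)C=C1
F5 | step 15 | tert-butyl{[(4R)-4-{[(tert-butyldiphenylsilyl)oxy]methyl}-4-(prop-2-yn-1-yl)cyclohexa-1,5-dien-1-yl]oxy}dimethylsilane | C#CC[C@]1(CO[Si](c2ccccc2)(c2ccccc2)C(C)(C)C)CC=C(O[Si](C)(C)C(C)(C)C)C=C1
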